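Atom numbering used throughout: ring A is N1–O2–C3–C3a–C6a, ring B is C3a–C4–C5–C6–C6a, C1'' is the first carbon of the chain on C3, and C1' is the first carbon of the chain on N1.

## Analysis of the target

Pyrinodemin B (22) is a cis-fused hexahydro-1H-cyclopenta[c]isoxazole in which N1 carries a 13-(pyridin-3-yl)tridecyl chain and C3 an 8-(pyridin-3-yl)octyl chain. The three stereocentres C3 (S), C3a (S) and C6a (R) are contiguous and their hydrogens all lie on the convex face of the bicycle, so the C3 chain points into the concave face, cis to C4. The sensitive elements are the weak N1–O2 bond, the oxidisable hydroxylamine nitrogen, and two unhindered pyridines that are basic, are alkylated by strong electrophiles and bind soft metal catalysts. The difficulty sits in ring A: an N–O bond has to be carried or made, the ring fusion must be cis in the right absolute sense, and C3 must hold its substituent on the more hindered face. That arrangement is the less stable one and cannot be reached by epimerisation. The strategy rests on the fact that C3 is bonded only to O2, C3a and an unbranched chain. It can therefore stay an sp carbon of an alkyne on C3a until O2 has been joined to it, and be made tetrahedral only afterwards. In the resulting 3-alkylidene bicycle, ring B itself tells the two faces of C3 apart, so the endo configuration should follow from hydrogen addition to the open convex face.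

## Retrosynthetic reasoning

The last bonds formed are C3–H and C1''–H. Removing them from 22 gives the (3Z)-3-alkylidene isoxazolidine 21, in which C3 is trigonal. Ring B covers the concave face of C3, so hydrogen must arrive from the convex face and leave the chain endo. The forward step has to saturate a trisubstituted enol ether without breaking N1–O2 and without reducing the pyridines.

Cutting O2–C3 of 21 gives the N,N-dialkylhydroxylamine 19, with C3≡C1'' as an alkyne on C3a and the N–OH group on the neighbouring ring carbon, cis to it. This cut is chosen over N1–C6a or N1–O2 because it leaves both ring-fusion centres in a plain cis-1,2-disubstituted cyclopentane and makes C3 stereochemically silent. Ring A is gained in one isomerisation that adds no atoms. The forward reaction must deliver oxygen, not nitrogen, to the proximal alkyne carbon in a 5-exo-dig closure. The catalyst must also be kept from the two pyridines, which is why 19 is to be converted in the flask into its bis(pyridinium) salt 20.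

The N1–C1' bond of 19 is cut next, giving the N-monosubstituted hydroxylamine 12 and the aldehyde 17, joined in the forward sense through the nitrone 18 and hydride reduction. Carbonyl condensation is preferred to N-alkylation with a chain bearing a leaving group, because such a chain would quaternise its own pyridine. The cut also makes the route convergent, with the two pyridine-terminated chains prepared separately.

The C6a–N1 bond is cut with inversion. Compound 12 comes from the doubly carbamate-protected 11, and 11 from the trans alcohol 9 and the N,O-bis-Boc hydroxylamine 10 by a Mitsunobu reaction. The cis relationship is thus derived from the trans relationship that epoxide opening provides. Direct SN2 displacement after sulfonylation of the hydroxyl group was not chosen, because so strongly alkylating a secondary carbon would also be attacked by the pyridine nitrogens. The Mitsunobu conditions are neutral, and the acidic N–H of 10 reacts only at nitrogen.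

In 9 the bond between the picolyl carbon and the chain is cut, giving the bromo alcohol 5 and 3-methylpyridine 6, which reacts as its lithio derivative 7 (5 being present as its alkoxide 8). The pyridine is attached at this point for two reasons. Earlier it would bind the Lewis acid needed for the epoxide opening, and later the carbanion 7 would attack the carbamate groups of 11. The lithium amide base at −78 °C is chosen here because 5 carries a propargylic stereocentre that harsher metalating conditions could disturb.

Compound 5 is one enantiomer of the racemic trans alcohol 4 and is to be obtained by enzymatic kinetic resolution at this cheap, early stage. Compound 4 is cut at the C3a–C3 bond into the meso epoxide 2 and the alkyne 1, which reacts as its lithium acetylide 3. Backside opening of the epoxide gives only the trans isomer, and this bond places the future C3 on the ring as an alkyne carbon from the start.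

The aldehyde 17 comes from the alcohol 16 by oxidation. Compound 16 is cut at the picolyl–chain bond into 6 and the bromo alcohol 13. Because 13 is achiral and has no base-sensitive position, 6 is metalated here by the classical sodium amide procedure and reacts as its sodio derivative 14, with 13 present as its sodium alkoxide 15. The same kind of carbon–carbon bond construction therefore serves both chains.

## Alternatives that were turned down

Alternative 1: Ring A is opened at N1–C6a and ring B is traced back to a meso cyclopentene diester, the dibenzoate A1.
- Forward course: a first palladium-catalysed allylic substitution on A1 would attach the future C3 carbon to C3a with desymmetrisation. After elaboration to the O-alkylhydroxylamine A2, zerovalent palladium would ionise the remaining benzoate. The N–H nitrogen would then attack the allyl terminus next to the side chain and close ring A as the cyclopentene A3.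
- For it: a chiral ligand sets the absolute configuration catalytically from the meso compound A1, so nothing is lost in a resolution. The double-inversion course of both substitutions secures the cis ring fusion. On these two points it is stronger than the chosen route.
- Against it: C3 is an exocyclic carbinol carbon in A2, so its configuration needs a separate acyclic 1,2-induction and an O–N bond formation of defined stereochemical course. The first substitution on A1 needs a stabilised carbon nucleophile whose activating groups must later be removed. A3 still requires an alkene hydrogenation next to the N–O bond, and the pyridines bind palladium as they bind gold.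
- Comparison: the sequence from A1 to A2 is estimated to be clearly longer than the eight steps that lead to 19. The chosen route pays with a resolution, but C3 needs no independent control because it is formed last under control by the bicycle.

Alternative 2: Both heteroatom bonds of ring A, N1–C6a and O2–C3, are cut at once, giving the enone A4 and the N-alkylhydroxylamine A5.
- Forward course: under chiral primary amine (iminium) catalysis the nitrogen of A5 would add to the β-carbon of A4 and the oxygen would close onto the carbonyl to give the cyclic hemiketal A6. A6 would then be reduced at C3 by hydride from the convex face.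
- For it: this is the most convergent plan. Two fragments of similar size form two ring bonds in one operation without protecting groups, without a metal that pyridines could bind, and with catalytic control of absolute configuration. On convergence and step count it is stronger than the chosen route.
- Against it: A4 is an α-branched enone with the β-carbon in a ring, a class that forms iminium ions reluctantly. The conjugate addition of a hydroxylamine is reversible, so the configuration at C6a can erode. C3a is set by a protonation that the catalyst does not control. A5 is a basic N-alkylhydroxylamine, not the N-acylated type for which asymmetric additions of this kind are established.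
- Comparison: the final hydride delivery to A6 uses the same convex-face bias as the chosen route, so nothing is gained at C3. The chosen route gives up convergence for a secure absolute configuration, fixed by an enzymatic resolution and an SN2 inversion.

Alternative 3: O2 is taken out from between N1 and C3, leading back to the cis-fused 7-alkynyl azetidine A7.
- Forward course: a peracid would oxidise the azetidine nitrogen of A7 to the N-oxide A8. A [1,2]-Meisenheimer shift of the propargylic carbon from nitrogen to oxygen would then expand the four-membered ring to the alkynyl isoxazolidine A9, and the alkyne would be hydrogenated.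
- For it: the N–O bond is made late, so no oxidisable hydroxylamine is carried through the synthesis, and ring strain and the propargylic migrating carbon both favour the shift. On the handling of sensitive intermediates it is stronger than the chosen route.
- Against it: the shift runs through C–N homolysis and radical-pair recombination, so the configuration of C3 can be lost. The propargyl radical can also recombine at its allenyl terminus. A8 has β-hydrogens in the tridecyl chain, so Cope elimination competes. The peracid also attacks the pyridines, and a stereodefined A7 is itself harder to make than 19. A9 then needs a full alkyne hydrogenation beside the N–O bond.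
- Comparison: the chosen route sets C3 by a polar, substrate-controlled addition of one equivalent of hydrogen, and the only free N–OH compounds it handles are 12 and 19, between steps 5 and 9.

Key step: step 9

## Route

Remark (assumption): the lipase is taken to show its usual preference for acylating the R carbinol centre of trans-2-substituted cycloalkanols. If the opposite enantiomer were acylated, 5 would be obtained from the acetate by methanolysis.

Step 1
Reactants: 1 8-bromooct-1-yne; 2 cyclopentene oxide
Product: 4 racemic trans-2-(8-bromooct-1-yn-1-yl)cyclopentan-1-ol, via lithium 8-bromooct-1-yn-1-ide 3 (not isolated)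
Conditions: 1, n-BuLi, THF, −78 °C; BF3·OEt2; then 2, −78 °C; H2O
Reagents that add atoms: none
Why: BF3-promoted opening of an epoxide by a lithium acetylide proceeds by backside attack and should give only the trans 1,2-relationship; the primary bromide is inert to the acetylide at −78 °C. The product is racemic because 2 is meso.

Step 2
Reactants: 4 racemic trans-2-(8-bromooct-1-yn-1-yl)cyclopentan-1-ol
Product: 5 (1S,2R)-2-(8-bromooct-1-yn-1-yl)cyclopentan-1-ol
Conditions: Novozym 435 (immobilised Candida antarctica lipase B), vinyl acetate, MTBE, 30 °C, to just past half conversion; chromatography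
Reagents that add atoms: none
Why: Lipase-catalysed kinetic resolution by transesterification; the enzyme should acylate the (1R,2S) enantiomer and leave (1S,2R)-5, whose enantiomeric purity can be raised by running slightly past half conversion. This fixes the absolute configuration of the future C3a.

Step 3
Reactants: 5 (1S,2R)-2-(8-bromooct-1-yn-1-yl)cyclopentan-1-ol; 6 3-methylpyridine
Product: 9 (1S,2R)-2-[9-(pyridin-3-yl)non-1-yn-1-yl]cyclopentan-1-ol, via (pyridin-3-ylmethyl)lithium 7 (not isolated), via lithium (1S,2R)-2-(8-bromooct-1-yn-1-yl)cyclopentan-1-olate 8 (not isolated)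
Conditions: 6 (2.6 equiv), LiN(i-Pr)2 (2.4 equiv), THF, −78 °C; then 5, −78 → 0 °C; H2O
Reagents that add atoms: none
Why: Lateral lithiation of 3-methylpyridine followed by SN2 alkylation of the picolyl anion at the primary bromide; one equivalent of 7 is spent on the hydroxyl group, and the lithium alkoxide 8 is a poor nucleophile at low temperature. The low temperature and the lithium counter-ion leave the propargylic C2–H alone, so no stereocentre is touched.

Step 4
Reactants: 9 (1S,2R)-2-[9-(pyridin-3-yl)non-1-yn-1-yl]cyclopentan-1-ol; 10 tert-butyl N-[(tert-butoxycarbonyl)oxy]carbamate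
Product: 11 tert-butyl N-[(tert-butoxycarbonyl)oxy]-N-{(1R,2R)-2-[9-(pyridin-3-yl)non-1-yn-1-yl]cyclopentyl}carbamate
Conditions: PPh3, DIAD, THF, 0 °C → rt
Reagents that add atoms: none
Why: Mitsunobu reaction; the acidic N–H of 10 is alkylated at nitrogen by the alkoxyphosphonium ion of 9 with inversion at C1, turning the trans alcohol into the cis-1,2-disubstituted cyclopentane (future C6a, R). The conditions are neutral, so the pyridine is not alkylated, and the C2–H is syn to the leaving group, so anti elimination toward the alkyne is not available.

Step 5
Reactants: 11 tert-butyl N-[(tert-butoxycarbonyl)oxy]-N-{(1R,2R)-2-[9-(pyridin-3-yl)non-1-yn-1-yl]cyclopentyl}carbamate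
Product: 12 N-{(1R,2R)-2-[9-(pyridin-3-yl)non-1-yn-1-yl]cyclopentyl}hydroxylamine
Conditions: TFA, CH2Cl2, 0 °C → rt; aq NaHCO3; used at once under argon
Reagents that add atoms: none
Why: Acidolysis of the tert-butyl carbamate and the tert-butyl carbonate (loss of the tert-butyl cation, then decarboxylation) frees N–H and O–H. The internal alkyne and the protonated pyridine are not affected.

Step 6
Reactants: 6 3-methylpyridine; 13 12-bromododecan-1-ol
Product: 16 13-(pyridin-3-yl)tridecan-1-ol, via (pyridin-3-ylmethyl)sodium 14 (not isolated), via sodium 12-bromododecan-1-olate 15 (not isolated)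
Conditions: 6 (2.6 equiv), NaNH2 (2.4 equiv), liq. NH3, −33 °C; then 13 in THF, −33 °C; NH3 evaporated; H2O
Reagents that add atoms: none
Why: Lateral metalation of 3-methylpyridine by sodium amide in liquid ammonia, the classical way to alkylate this picoline, followed by SN2 alkylation at the primary bromide; the first equivalent of 14 deprotonates the hydroxyl group and the second displaces bromide from 15. The partner 13 has no stereocentre or acidic C–H that the stronger sodium base could disturb, and the excess of 6 over NaNH2 should leave little free amide to attack the bromide.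

Step 7
Reactants: 16 13-(pyridin-3-yl)tridecan-1-ol
Product: 17 13-(pyridin-3-yl)tridecanal
Conditions: TEMPO (10 mol %), PhI(OAc)2, CH2Cl2, rt
Reagents that add atoms: none
Why: Nitroxyl-catalysed (oxoammonium) oxidation of a primary alcohol; it should stop at the aldehyde in the absence of water and does not oxidise the pyridine nitrogen.

Step 8
Reactants: 12 N-{(1R,2R)-2-[9-(pyridin-3-yl)non-1-yn-1-yl]cyclopentyl}hydroxylamine; 17 13-(pyridin-3-yl)tridecanal
Product: 19 N-{(1R,2R)-2-[9-(pyridin-3-yl)non-1-yn-1-yl]cyclopentyl}-N-[13-(pyridin-3-yl)tridecyl]hydroxylamine, via (Z)-aldonitrone 18 (not isolated)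
Conditions: MgSO4, CH2Cl2, rt; then NaBH4, MeOH, 0 °C; under argon
Reagents that add atoms: none
Why: Condensation of an N-monosubstituted hydroxylamine with an aldehyde gives the nitrone, and hydride reduction of its C=N bond gives the N,N-dialkylhydroxylamine. The nitrone cannot add to the tethered alkyne, since the cycloadduct would hold a bridgehead double bond, and no stereocentre is touched.

Step 9
Reactants: 19 N-{(1R,2R)-2-[9-(pyridin-3-yl)non-1-yn-1-yl]cyclopentyl}-N-[13-(pyridin-3-yl)tridecyl]hydroxylamine
Product: 21 (3Z,3aS,6aR)-3-[8-(pyridin-3-yl)octylidene]-1-[13-(pyridin-3-yl)tridecyl]hexahydro-1H-cyclopenta[c]isoxazole, via bis(pyridinium) bis(triflimide) salt 20 (not isolated)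
Conditions: HNTf2 (2.0 equiv), 4 Å MS, CH2Cl2, 0 °C; Ph3PAuNTf2 (5 mol %), rt; then Et3N
Reagents that add atoms: none
Why: Two equivalents of HNTf2 first place protons on the basic nitrogens, by preference on the two pyridines (20), so that little free pyridine is left to tie up the catalyst, while fast proton exchange should keep enough hydroxylamine free to react. [Ph3PAu]+ then coordinates the C3≡C1'' triple bond and the hydroxylamine oxygen attacks C3 anti to gold, forming O2–C3 and closing ring A in a 5-exo-dig mode; loss of the O–H proton and protodeauration with retention leave O2 and C2'' cis, that is the Z enol ether. The closest known reaction type is the intramolecular hydroalkoxylation of 4-alkyn-1-ols to 2-alkylidene tetrahydrofurans under monovalent gold catalysis, and hydroxylamine O–H groups are established nucleophiles in metal-catalysed additions to alkynes and allenes. No stereocentre is formed: C3 stays trigonal, and C3a and C6a, set in steps 2 and 4, are not involved. The step needs oxygen over nitrogen attack and exo over endo closure. Nitrogen could reach C3 only through a four-membered ring and C1'' only in a 5-endo mode that builds a fully substituted N-hydroxyammonium centre beside the ring fusion, an attack expected to be slower and reversible, whereas O-attack is made irreversible by proton loss and protodeauration. The cis-1,2 arrangement on the cyclopentane holds the oxygen over the proximal alkyne carbon, and alkyl-substituted alkynes with this tether length normally close exo; the pyridinium acid keeps the vinyl-gold intermediate short-lived, which should suppress N–O cleavage from it.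

Step 10
Reactants: 21 (3Z,3aS,6aR)-3-[8-(pyridin-3-yl)octylidene]-1-[13-(pyridin-3-yl)tridecyl]hexahydro-1H-cyclopenta[c]isoxazole
Product: 22 (3S,3aS,6aR)-3-[8-(pyridin-3-yl)octyl]-1-[13-(pyridin-3-yl)tridecyl]hexahydro-1H-cyclopenta[c]isoxazole (pyrinodemin B)
Conditions: H2 (1 atm), 5 % Rh/Al2O3, EtOAc, Et3N (trace), rt
Reagents that add atoms: none
Why: Heterogeneous syn hydrogenation of the trisubstituted enol ether; rhodium is chosen for its low tendency to hydrogenolyse C–O and N–O bonds and is used under neutral conditions at 1 atm to spare the pyridine rings, whereas [Ir(cod)(PCy3)(py)]PF6 would be blocked by them. Ring B shields the concave face of C3, so both hydrogens should arrive from the convex face: H3 becomes cis to H3a and H6a and the chain is pushed endo, giving 3S.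

## Compound list

1 | 8-bromooct-1-yne | C#CCCCCCCBr | starting material
2 | cyclopentene oxide (6-oxabicyclo[3.1.0]hexane) | C1CC2OC2C1 | starting material
3 | lithium 8-bromooct-1-yn-1-ide | [Li+].[C-]#CCCCCCCBr | intermediate (not isolated)
4 | racemic trans-2-(8-bromooct-1-yn-1-yl)cyclopentan-1-ol (equal amounts of the 1S,2R and 1R,2S enantiomers) | O[C@H]1CCC[C@@H]1C#CCCCCCCBr.O[C@@H]1CCC[C@H]1C#CCCCCCCBr | intermediate
5 | (1S,2R)-2-(8-bromooct-1-yn-1-yl)cyclopentan-1-ol | O[C@H]1CCC[C@@H]1C#CCCCCCCBr | intermediate
6 | 3-methylpyridine | Cc1cccnc1 | starting material
7 | (pyridin-3-ylmethyl)lithium | [Li+].[CH2-]c1cccnc1 | intermediate (not isolated)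
8 | lithium (1S,2R)-2-(8-bromooct-1-yn-1-yl)cyclopentan-1-olate | [Li+].[O-][C@H]1CCC[C@@H]1C#CCCCCCCBr | intermediate (not isolated)
9 | (1S,2R)-2-[9-(pyridin-3-yl)non-1-yn-1-yl]cyclopentan-1-ol | O[C@H]1CCC[C@@H]1C#CCCCCCCCc1cccnc1 | intermediate
10 | tert-butyl N-[(tert-butoxycarbonyl)oxy]carbamate | CC(C)(C)OC(=O)NOC(=O)OC(C)(C)C | starting material
11 | tert-butyl N-[(tert-butoxycarbonyl)oxy]-N-{(1R,2R)-2-[9-(pyridin-3-yl)non-1-yn-1-yl]cyclopentyl}carbamate | CC(C)(C)OC(=O)N(OC(=O)OC(C)(C)C)[C@@H]1CCC[C@@H]1C#CCCCCCCCc1cccnc1 | intermediate
12 | N-{(1R,2R)-2-[9-(pyridin-3-yl)non-1-yn-1-yl]cyclopentyl}hydroxylamine | ON[C@@H]1CCC[C@@H]1C#CCCCCCCCc1cccnc1 | intermediate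
13 | 12-bromododecan-1-ol | OCCCCCCCCCCCCBr | starting material
14 | (pyridin-3-ylmethyl)sodium | [Na+].[CH2-]c1cccnc1 | intermediate (not isolated)
15 | sodium 12-bromododecan-1-olate | [Na+].[O-]CCCCCCCCCCCCBr | intermediate (not isolated)
16 | 13-(pyridin-3-yl)tridecan-1-ol | OCCCCCCCCCCCCCc1cccnc1 | intermediate
17 | 13-(pyridin-3-yl)tridecanal | O=CCCCCCCCCCCCCc1cccnc1 | intermediate
18 | (Z)-N-{(1R,2R)-2-[9-(pyridin-3-yl)non-1-yn-1-yl]cyclopentyl}-13-(pyridin-3-yl)tridecan-1-imine N-oxide | [O-]/[N+](=C\CCCCCCCCCCCCc1cccnc1)[C@@H]1CCC[C@@H]1C#CCCCCCCCc1cccnc1 | intermediate (not isolated)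
19 | N-{(1R,2R)-2-[9-(pyridin-3-yl)non-1-yn-1-yl]cyclopentyl}-N-[13-(pyridin-3-yl)tridecyl]hydroxylamine | c1cncc(CCCCCCCCCCCCCN(O)[C@@H]2CCC[C@@H]2C#CCCCCCCCc2cccnc2)c1 | intermediate
20 | bis(pyridinium) bis[bis(trifluoromethanesulfonyl)azanide] salt of 19 | c1c[nH+]cc(CCCCCCCCCCCCCN(O)[C@@H]2CCC[C@@H]2C#CCCCCCCCc2ccc[nH+]c2)c1.O=S(=O)([N-]S(=O)(=O)C(F)(F)F)C(F)(F)F.O=S(=O)([N-]S(=O)(=O)C(F)(F)F)C(F)(F)F | intermediate (not isolated)
21 | (3Z,3aS,6aR)-3-[8-(pyridin-3-yl)octylidene]-1-[13-(pyridin-3-yl)tridecyl]hexahydro-1H-cyclopenta[c]isoxazole | c1cncc(CCCCCCCCCCCCCN2O/C(=C\CCCCCCCc3cccnc3)[C@H]3CCC[C@H]32)c1 | intermediate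
22 | (3S,3aS,6aR)-3-[8-(pyridin-3-yl)octyl]-1-[13-(pyridin-3-yl)tridecyl]hexahydro-1H-cyclopenta[c]isoxazole (pyrinodemin B) | c1cncc(CCCCCCCCCCCCCN2O[C@@H](CCCCCCCCc3cccnc3)[C@H]3CCC[C@H]32)c1 | target

## Step count and least certain steps

Total step count: 10. Longest linear sequence: 8 steps (steps 1, 2, 3, 4, 5, 8, 9 and 10); steps 6 and 7 form the side branch.

Step 9 (key step). The processes most likely to interfere are:
- binding or reduction of the gold catalyst by the hydroxylamine or by residual free pyridine, since the three nitrogens are of similar basicity and share the two protons;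
- endo closure, by oxygen attack at C1'' or by nitrogen attack at C1'' with loss of the O–H proton;
- heterolysis of the N–O bond in the vinyl-gold intermediate (internal redox) in place of protodeauration.

All three arise from the way a cationic gold centre activates the alkyne in a molecule that holds three nitrogen bases. The fallback sets out from 19 and returns at 21 without a metal. KOt-Bu in DMSO/THF at rt deprotonates the N–OH group to the potassium hydroxylaminate F1. Its oxygen should add to C3 in the same 5-exo-dig, anti sense, and the vinyl anion is protonated by t-BuOH to the same Z enol ether. The weakness of this variant is base-induced alkyne–allene isomerisation through C3a, so it would be run at the lowest temperature that gives turnover.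

Step 10. What may go wrong is hydrogenolysis of N1–O2 or of the vinylic O2–C3 bond, partial reduction of a pyridine ring, slowing of the catalyst by pyridine adsorption, or migration of the double bond to C3=C3a before reduction, which would erase C3a. These all stem from chemistry at a metal surface. The fallback replaces it by ionic hydrogenation; it makes no new compound, so its entry below is F0. It sets out from 21 and returns at 22: Et3SiH and TFA in CH2Cl2 at −20 °C protonate C1'', and the silane delivers hydride to the resulting C3 oxocarbenium ion from the convex face. The facial bias is the same, and no metal surface is present to cleave the N–O bond or reduce the pyridines.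

Step 4. What may go wrong is elimination of the activated alcohol toward C5, or failure of the bulky bis-carbamate nitrogen to displace at the secondary carbon beside the alkynyl group. The fallback keeps the inversion but uses a small nucleophile and makes the N–O bond afterwards. It sets out from 9 and returns at 19, bypassing 11, 12 and 18.
- Mitsunobu azidation of 9 (diphenylphosphoryl azide, PPh3, DIAD) gives the cis azide F2.
- Staudinger reduction (PPh3, THF/H2O) gives the amine F3.
- Reductive amination with 17 (NaBH(OAc)3) gives the secondary amine F4.
- Oxidation with dibenzoyl peroxide buffered by K2HPO4 gives the O-benzoyl hydroxylamine F5.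
- Methanolysis (NaOMe, MeOH) gives 19.

Step 2. What may go wrong is insufficient discrimination between the enantiomers by the enzyme, so that 5 is not obtained enantiomerically pure at a useful conversion; the selectivity of a lipase for a new substrate cannot be predicted with certainty. The fallback sets out from 4 and returns at 5. Esterification with (2S)-2-methoxy-2-phenylacetic acid (DCC, DMAP) gives the diastereomeric esters F6 and F7. These are separated by chromatography, and F6 is saponified (LiOH, THF/H2O, 0 °C) to 5.

## Further compounds

F1 | step 9 | potassium N-{(1R,2R)-2-[9-(pyridin-3-yl)non-1-yn-1-yl]cyclopentyl}-N-[13-(pyridin-3-yl)tridecyl]hydroxylaminate (O-potassium salt of 19) | [K+].[O-]N(CCCCCCCCCCCCCc1cccnc1)[C@@H]1CCC[C@@H]1C#CCCCCCCCc1cccnc1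
F0 | step 10 | none | none
F2 | step 4 | 3-{9-[(1R,2R)-2-azidocyclopentyl]non-8-yn-1-yl}pyridine | [N-]=[N+]=N[C@@H]1CCC[C@@H]1C#CCCCCCCCc1cccnc1
F3 | step 4 | (1R,2R)-2-[9-(pyridin-3-yl)non-1-yn-1-yl]cyclopentan-1-amine | N[C@@H]1CCC[C@@H]1C#CCCCCCCCc1cccnc1
F4 | step 4 | N-{(1R,2R)-2-[9-(pyridin-3-yl)non-1-yn-1-yl]cyclopentyl}-13-(pyridin-3-yl)tridecan-1-amine | c1cncc(CCCCCCCCCCCCCN[C@@H]2CCC[C@@H]2C#CCCCCCCCc2cccnc2)c1
F5 | step 4 | O-benzoyl-N-{(1R,2R)-2-[9-(pyridin-3-yl)non-1-yn-1-yl]cyclopentyl}-N-[13-(pyridin-3-yl)tridecyl]hydroxylamine | c1cncc(CCCCCCCCCCCCCN(OC(=O)c3ccccc3)[C@@H]2CCC[C@@H]2C#CCCCCCCCc2cccnc2)c1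
F6 | step 2 | (1S,2R)-2-(8-bromooct-1-yn-1-yl)cyclopentyl (2S)-2-methoxy-2-phenylacetate | CO[C@@H](c1ccccc1)C(=O)O[C@H]1CCC[C@@H]1C#CCCCCCCBr
F7 | step 2 | (1R,2S)-2-(8-bromooct-1-yn-1-yl)cyclopentyl (2S)-2-methoxy-2-phenylacetate | CO[C@@H](c1ccccc1)C(=O)O[C@@H]1CCC[C@H]1C#CCCCCCCBr
A1 | alternative 1 | cis-cyclopent-4-ene-1,3-diyl dibenzoate (meso) | O=C(O[C@H]1C[C@@H](OC(=O)c2ccccc2)C=C1)c1ccccc1
A2 | alternative 1 | cis-4-{(1S)-9-(pyridin-3-yl)-1-[({13-(pyridin-3-yl)tridecyl}amino)oxy]nonyl}cyclopent-2-en-1-yl benzoate | c1cncc(CCCCCCCCCCCCCNO[C@@H](CCCCCCCCc2cccnc2)[C@H]2C[C@@H](OC(=O)c3ccccc3)C=C2)c1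
A3 | alternative 1 | (3S,3aS,6aR)-3-[8-(pyridin-3-yl)octyl]-1-[13-(pyridin-3-yl)tridecyl]-3,3a,4,6a-tetrahydro-1H-cyclopenta[c]isoxazole | c1cncc(CCCCCCCCCCCCCN2O[C@@H](CCCCCCCCc3cccnc3)[C@H]3CC=C[C@H]32)c1
A4 | alternative 2 | 1-(cyclopent-1-en-1-yl)-9-(pyridin-3-yl)nonan-1-one | O=C(CCCCCCCCc1cccnc1)C1=CCCC1
A5 | alternative 2 | N-[13-(pyridin-3-yl)tridecyl]hydroxylamine | ONCCCCCCCCCCCCCc1cccnc1
A6 | alternative 2 | (3aS,6aR)-3-[8-(pyridin-3-yl)octyl]-1-[13-(pyridin-3-yl)tridecyl]hexahydro-1H-cyclopenta[c]isoxazol-3-ol (either C3 anomer) | c1cncc(CCCCCCCCCCCCCN2OC(O)(CCCCCCCCc3cccnc3)[C@H]3CCC[C@H]32)c1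
A7 | alternative 3 | cis-fused 7-[8-(pyridin-3-yl)oct-1-yn-1-yl]-6-[13-(pyridin-3-yl)tridecyl]-6-azabicyclo[3.2.0]heptane | c1cncc(CCCCCCCCCCCCCN2[C@@H](C#CCCCCCCc3cccnc3)[C@H]3CCC[C@H]32)c1
A8 | alternative 3 | cis-fused 7-[8-(pyridin-3-yl)oct-1-yn-1-yl]-6-[13-(pyridin-3-yl)tridecyl]-6-azabicyclo[3.2.0]heptane 6-oxide | c1cncc(CCCCCCCCCCCCC[N+]2([O-])[C@@H](C#CCCCCCCc3cccnc3)[C@H]3CCC[C@H]32)c1
A9 | alternative 3 | (3R,3aS,6aR)-3-[8-(pyridin-3-yl)oct-1-yn-1-yl]-1-[13-(pyridin-3-yl)tridecyl]hexahydro-1H-cyclopenta[c]isoxazole | c1cncc(CCCCCCCCCCCCCN2O[C@@H](C#CCCCCCCc3cccnc3)[C@H]3CCC[C@H]32)c1
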